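At 10.0 h in the green run the target reads 32.0% and the substrate 0.4%, so 67.6% of the charge sits in an unread pool. At 20.0 h that pool has shrunk to 41.2%.

the same everywhere: substrate 0.090 M; free catalyst 0.39 mol%

| run | coupling partner | protic impurity | remark | time |
|---|---|---|---|---|
| violet | 2.5 equiv | 0.018 M | run made earlier |  |
| green | 2.5 equiv | 0.0090 M | run made earlier |  |
| teal | 2.5 equiv | 0.036 M | run made earlier |  |
| north-west | 2.50 equiv | 0.0180 M | a single well-mixed tank run continuously and read at steady state, 150 h in it on average |  |
| west | 2.50 equiv | 0.0180 M | everything together in a closed stirred flask, run for 15 h | 15 h |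
| north-east | 2.50 equiv (fed, over 7.50 h) | 0.0180 M | a stirred flask in which coupling partner is dosed at a steady rate over 7.50 h without added volume, worked up at 15 h | 15 h |
| east | 2.50 equiv | 0.0180 M | one stirred flow tank at steady state, fed with the mixture as stated, mean residence time 15 h |  |

| run | time / h | target / % | substrate / % |
|---|---|---|---|
| violet | 1.00 | 1.9 | 63.2 |
| violet | 3.00 | 7.8 | 26.6 |
| violet | 5.00 | 13.4 | 13.1 |
| violet | 8.00 | 24.3 | 3.3 |
| violet | 12.0 | 38.0 | 1.7 |
| violet | 15.0 | 46.4 | 0.6 |
| green | 1.33 | 1.2 | 54.8 |
| green | 4.00 | 12.0 | 17.6 |
| green | 6.00 | 17.9 | 8.4 |
| green | 10.0 | 32.0 | 0.4 |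
| green | 15.0 | 46.1 | 1.4 |
| green | 20.0 | 58.8 | 0 |
| teal | 1.33 | 2.2 | 54.1 |
| teal | 2.50 | 6.3 | 32.3 |
| teal | 4.00 | 9.7 | 16.8 |
| teal | 6.00 | 18.5 | 9.5 |
| teal | 10.0 | 30.2 | 0 |
| teal | 20.0 | 55.6 | 0 |

(scatter of a reading: 1 percentage point)

- the stated concentrations are those of everything mixed, before any reaction; amounts are the same in each set-up
- the feed brings no volume worth counting
- the earlier runs were made in a closed, stirred flask

* order of the set-ups by the amount of target at the outlet or at the end, in percent of the substrate put in, highest first (north-west / west / north-east / east)
* amount of target at the outlet or at the end, in percent of the substrate put in, north-west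
* amount of target at the outlet or at the end, in percent of the substrate put in, west
* amount of target at the outlet or at the end, in percent of the substrate put in, north-east
* amount of target at the outlet or at the end, in percent of the substrate put in, east

I treat the pool's decline in the green run as exponential, which gives a pool time, the mean stay of material in the unread pool, of 20.2 h. The violet run's substrate reading at 5.00 h gives a mean substrate time of 2.46 h, so by these readings the pool is the slower stage.

I then replace the substrate's curve by its mean, as if the whole charge entered the pool at 2.46 h, and I carry the pool time unaltered from the green run, at 0.0090 M of protic impurity, to the violet run, at 0.018 M. This predicts 46.3% at 15.0 h in the violet run, where the reading is 46.4% with a scatter of 1 percentage point. West has the violet charge and time, so I take that reading for west.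

In a well-mixed tank at steady state, a first-order stage passes on a share of what enters it equal to residence time over residence time plus stage time. For east, at a mean residence time of 15 h, I therefore reckon 36.6%.

The forecast, which rests on “a hidden intermediate pool, which drains slowly to target”, orders the set-ups north-west > west > north-east > east, with 86%, 46.5%, 41% and 36.5% in that order.

The flask gives north-west > west > north-east > east, with 85.9%, 45.7%, 40.5% and 36.8% in that order.

    free catalyst + open intermediate ⇌ catalyst intermediate (K = 17.0 M⁻¹, k = 10.0 M⁻¹ min⁻¹)
    coupling partner + catalyst intermediate → free catalyst + target (k = 3.00 M⁻¹ min⁻¹)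
    target → over-reaction product (k = 5.10 × 10⁻⁷ min⁻¹)
    substrate + free catalyst → free catalyst + open intermediate (k = 40.0 M⁻¹ min⁻¹)
    2 free catalyst ⇌ resting dimer, settled at all times (K = 1700 M⁻¹)
    coupling partner + protic impurity → quenched reagent (k = 0.110 M⁻¹ min⁻¹)

East delivers 36.8% of target, against my 36.6%. Its outlet holds 13.6% of the substrate, and my substrate time leaves a share of 14.1%. I now use the pool time on north-west, at 150 h on average: the two stages pass 86.7%, and that tank delivers 85.9%.

The runs are calculated on assumed constants.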